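**Plan**

- Retrosynthesis (carotenoid locants, primed for the seco half): the acyl–alkenyl bond C6'–C7' is cut first (thioester + alkenylstannane). The polyene is then cut at C11'=C12' and C11=C12 (two Horner–Wadsworth–Emmons olefinations on a C10 bisphosphonate), and the ring–chain bond C6–C7 by a Stille coupling.
- Enabling feature: C6' is a carbonyl on the quaternary carbon C1' and faces the methyl ketone C5' across a cut ring bond. The seco end (C1'–C6', three methyls, C3') is therefore the ring of (4R,6R)-actinol opened between C5' and C6'. This ketone can enolise only towards its methyl-bearing carbon, and ozonolysis of that single silyl enol ether gives the methyl ketone and an α-quaternary carboxyl whose thioester has no α-hydrogen.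
- The trihydroxycyclohexane ring C1–C6 at the other end is the same actinol ring kept closed, so one chiral-pool ketone supplies both ends.
- Forward order: (a) actinol myristate → silyl enol ether → ozonolysis → S-phenyl thioester; (b) actinol → enol triflate → Stille coupling → C15 trienal → epoxide → triol aldehyde; (c) C10 dialdehyde → bisphosphonate, olefinated first with a stannyl dienal, then with the triol aldehyde; (d) the unprotected triol nonaenylstannane and the thioester are joined last.
- Stereochemistry: C3 and C3' are C4 of actinol and are never touched. C6 and C5 come from hydroxyl-directed epoxidation on the face of the C3 hydroxyl, followed by opening with water at C5 with inversion. All nine C=C bonds are E, from E-configured reagents, stereoretentive couplings and E-selective olefinations.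

Key step: step 19

Remark: (4R,6R)-actinol, (2E)-3-methylpent-2-en-4-yn-1-ol and (2E,4E,6E)-2,7-dimethylocta-2,4,6-trienedial are taken as commercial; all polyene and stannane work is assumed to be done under argon with exclusion of light.

**Fragment A: thioester**

Step 1
Reactants: 1 (4R,6R)-4-hydroxy-2,2,6-trimethylcyclohexan-1-one (actinol); 2 tetradecanoyl chloride
Product: 3 (1R,3R)-3,5,5-trimethyl-4-oxocyclohexyl tetradecanoate
Conditions: pyridine, DMAP (cat.), CH2Cl2, 0 °C → rt
Reagents that add atoms: none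
Why: DMAP-catalysed esterification of the only hydroxyl; the C–O bond of the carbinol carbon is not broken, so its R configuration (the future 3'S centre) is kept.

Step 2
Reactants: 3 (1R,3R)-3,5,5-trimethyl-4-oxocyclohexyl tetradecanoate
Product: 4 (1R)-3,5,5-trimethyl-4-(trimethylsilyloxy)cyclohex-3-en-1-yl tetradecanoate
Conditions: TMSOTf, Et3N, CH2Cl2, 0 °C → rt
Reagents that add atoms: trimethylsilyl trifluoromethanesulfonate, C[Si](C)(C)OS(=O)(=O)C(F)(F)F
Why: Soft enolisation and O-silylation (silyl enol ether formation): the ketone has a single α-hydrogen, on the methyl-bearing carbon, so only one regioisomer can form and the methyl stereocentre, no longer needed, is erased, while the slower-enolising ester should stay intact.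

Step 3
Reactants: 4 (1R)-3,5,5-trimethyl-4-(trimethylsilyloxy)cyclohex-3-en-1-yl tetradecanoate
Product: 6 (4S)-2,2-dimethyl-6-oxo-4-(tetradecanoyloxy)heptanoic acid, via silyl ester 5 (not isolated)
Conditions: O3, CH2Cl2, −78 °C; Me2S, −78 °C → rt; H2O work-up
Reagents that add atoms: ozone, [O-][O+]=O
Why: Ozonolysis of a silyl enol ether should cut the electron-rich C=C bond into the C5' methyl ketone and the C6' silyl ester, which water hydrolyses to the acid; the reductive, non-basic quench keeps the myristate that now lies β to a ketone, and the carbinol stereocentre is untouched.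

Step 4
Reactants: 6 (4S)-2,2-dimethyl-6-oxo-4-(tetradecanoyloxy)heptanoic acid
Product: 7 S-phenyl (4S)-2,2-dimethyl-6-oxo-4-(tetradecanoyloxy)heptanethioate
Conditions: PhSH, DCC, DMAP (cat.), CH2Cl2, 0 °C → rt
Reagents that add atoms: thiophenol, Sc1ccccc1
Why: Steglich thioesterification: the acylpyridinium formed from the carbodiimide-activated acid is captured by the soft thiol even at the neopentyl-type carboxyl, under conditions too weakly basic for E1cB loss of the β-acyloxy group.

**Stannyl C6 unit and C16 phosphonate**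

Step 5
Reactants: 8 (2E)-3-methylpent-2-en-4-yn-1-ol
Product: 9 (2E,4E)-3-methyl-5-(tributylstannyl)penta-2,4-dien-1-ol
Conditions: Bu3SnH, PdCl2(PPh3)2 (2 mol %), THF, 0 °C → rt
Reagents that add atoms: tributyltin hydride, CCCC[SnH](CCCC)CCCC
Why: Palladium-catalysed hydrostannation: syn addition of Sn–H to the terminal alkyne of the conjugated enyne should place tin on the terminal carbon and give the 4E alkenylstannane, the 2E bond being kept.

Step 6
Reactants: 9 (2E,4E)-3-methyl-5-(tributylstannyl)penta-2,4-dien-1-ol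
Product: 10 (2E,4E)-3-methyl-5-(tributylstannyl)penta-2,4-dienal
Conditions: MnO2, CH2Cl2, rt
Reagents that add atoms: none
Why: Allylic oxidation with MnO2 is neutral and selective for the allylic alcohol, so the C–Sn bond and both E double bonds should survive.

Step 7
Reactants: 11 (2E,4E,6E)-2,7-dimethylocta-2,4,6-trienedial
Product: 12 (2E,4E,6E)-2,7-dimethylocta-2,4,6-triene-1,8-diol
Conditions: NaBH4, MeOH/THF, 0 °C
Reagents that add atoms: none
Why: Borohydride 1,2-reduction of both conjugated aldehydes; there is no stereocentre to set and the triene geometry is kept.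

Step 8
Reactants: 12 (2E,4E,6E)-2,7-dimethylocta-2,4,6-triene-1,8-diol
Product: 13 (2E,4E,6E)-1,8-dibromo-2,7-dimethylocta-2,4,6-triene
Conditions: PBr3, pyridine (cat.), Et2O, −10 → 0 °C
Reagents that add atoms: phosphorus tribromide, BrP(Br)Br
Why: Conversion of the primary allylic alcohols to bromides with PBr3 (substitution via phosphite esters) at low temperature, where allylic transposition should be minor; the dibromide is used at once.

Step 9
Reactants: 13 (2E,4E,6E)-1,8-dibromo-2,7-dimethylocta-2,4,6-triene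
Product: 14 tetraethyl [(2E,4E,6E)-2,7-dimethylocta-2,4,6-triene-1,8-diyl]bis(phosphonate)
Conditions: P(OEt)3, toluene, 110 °C
Reagents that add atoms: triethyl phosphite, CCOP(OCC)OCC
Why: Michaelis–Arbuzov reaction at both primary allylic bromides gives the bisphosphonate with the all-E triene unchanged.

Step 10
Reactants: 14 tetraethyl [(2E,4E,6E)-2,7-dimethylocta-2,4,6-triene-1,8-diyl]bis(phosphonate); 10 (2E,4E)-3-methyl-5-(tributylstannyl)penta-2,4-dienal
Product: 16 diethyl [(2E,4E,6E,8E,10E,12E)-2,7,11-trimethyl-13-(tributylstannyl)trideca-2,4,6,8,10,12-hexaen-1-yl]phosphonate, via sodium carbanion 15 (not isolated)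
Conditions: 14 (3 equiv), NaN(SiMe3)2 (1.1 equiv), THF, −78 °C; then 10 (1 equiv), −78 → 0 °C
Reagents that add atoms: none
Why: Horner–Wadsworth–Emmons olefination: with the bisphosphonate in excess the monoanion should react once with the enal to form the C11'=C12' bond with E geometry, and the surplus 14 is recovered.

**Ring fragment: triol aldehyde**

Step 11
Reactants: 1 (4R,6R)-4-hydroxy-2,2,6-trimethylcyclohexan-1-one
Product: 17 (4R,6R)-4-(tert-butyldimethylsilyloxy)-2,2,6-trimethylcyclohexan-1-one
Conditions: TBSCl, imidazole, DMF, rt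
Reagents that add atoms: tert-butyldimethylsilyl chloride, CC(C)(C)[Si](C)(C)Cl
Why: Silylation of the secondary alcohol protects it through enolate and coupling chemistry without touching either stereocentre.

Step 12
Reactants: 17 (4R,6R)-4-(tert-butyldimethylsilyloxy)-2,2,6-trimethylcyclohexan-1-one
Product: 19 (4R)-4-(tert-butyldimethylsilyloxy)-2,6,6-trimethylcyclohex-1-en-1-yl trifluoromethanesulfonate, via potassium enolate 18 (not isolated)
Conditions: KN(SiMe3)2, THF, −78 °C; then PhNTf2, −78 → 0 °C
Reagents that add atoms: N-phenylbis(trifluoromethanesulfonimide), O=S(=O)(N(c1ccccc1)S(=O)(=O)C(F)(F)F)C(F)(F)F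
Why: O-Triflation of the enolate (enol triflate formation): enolisation is possible only towards the methyl-bearing carbon, so a single tetrasubstituted enol triflate should form; the methyl stereocentre is erased and the silyloxy centre is kept.

Step 13
Reactants: 19 (4R)-4-(tert-butyldimethylsilyloxy)-2,6,6-trimethylcyclohex-1-en-1-yl trifluoromethanesulfonate; 9 (2E,4E)-3-methyl-5-(tributylstannyl)penta-2,4-dien-1-ol
Product: 20 (2E,4E)-5-[(4R)-4-(tert-butyldimethylsilyloxy)-2,6,6-trimethylcyclohex-1-en-1-yl]-3-methylpenta-2,4-dien-1-ol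
Conditions: Pd2(dba)3 (2.5 mol %), AsPh3 (20 mol %), NMP, 60 °C
Reagents that add atoms: none
Why: Stille coupling: oxidative addition of zerovalent palladium into the hindered enol triflate is helped by the weakly binding AsPh3 in polar NMP, and transmetalation and reductive elimination proceed with retention, so the E,E geometry of 9 is transferred to the new C7=C8 and C9=C10 bonds.

Step 14
Reactants: 20 (2E,4E)-5-[(4R)-4-(tert-butyldimethylsilyloxy)-2,6,6-trimethylcyclohex-1-en-1-yl]-3-methylpenta-2,4-dien-1-ol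
Product: 21 (2E,4E)-5-[(4R)-4-(tert-butyldimethylsilyloxy)-2,6,6-trimethylcyclohex-1-en-1-yl]-3-methylpenta-2,4-dienal
Conditions: MnO2, CH2Cl2, rt
Reagents that add atoms: none
Why: Selective MnO2 oxidation of the primary allylic alcohol to the trienal, whose electron-poor C9=C10 bond will later stay out of the epoxidation; geometry and stereocentre are kept.

Step 15
Reactants: 21 (2E,4E)-5-[(4R)-4-(tert-butyldimethylsilyloxy)-2,6,6-trimethylcyclohex-1-en-1-yl]-3-methylpenta-2,4-dienal
Product: 22 (2E,4E)-5-[(4R)-4-hydroxy-2,6,6-trimethylcyclohex-1-en-1-yl]-3-methylpenta-2,4-dienal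
Conditions: Bu4NF, AcOH, THF, 0 °C → rt
Reagents that add atoms: none
Why: Fluoride cleavage of the silyl ether, buffered with acetic acid so that the enal is not exposed to basic fluoride; the carbinol centre is untouched and the hydroxyl is freed to direct the next step.

Step 16
Reactants: 22 (2E,4E)-5-[(4R)-4-hydroxy-2,6,6-trimethylcyclohex-1-en-1-yl]-3-methylpenta-2,4-dienal
Product: 23 (2E,4E)-5-[(1R,4S,6S)-4-hydroxy-2,2,6-trimethyl-7-oxabicyclo[4.1.0]heptan-1-yl]-3-methylpenta-2,4-dienal (5,6-epoxide syn to the C3 hydroxyl)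
Conditions: VO(acac)2 (5 mol %), t-BuOOH, toluene, 0 °C → rt
Reagents that add atoms: tert-butyl hydroperoxide, CC(C)(C)OO
Why: Hydroxyl-directed epoxidation: the vanadium peroxide bound to the homoallylic C3 alkoxide should deliver oxygen to the C5=C6 bond on the face of the C3 hydroxyl, which fixes C6 as R (and C5, for the time being, as S), while the C7=C8 and electron-poor C9=C10 bonds are out of reach.

Step 17
Reactants: 23 (2E,4E)-5-[(1R,4S,6S)-4-hydroxy-2,2,6-trimethyl-7-oxabicyclo[4.1.0]heptan-1-yl]-3-methylpenta-2,4-dienal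
Product: 24 (2E,4E)-3-methyl-5-[(1R,2R,4S)-1,2,4-trihydroxy-2,6,6-trimethylcyclohexyl]penta-2,4-dienal
Conditions: HClO4 (cat.), THF/H2O, 0 °C
Reagents that add atoms: water, O
Why: Acid-catalysed epoxide hydrolysis: water should attack the protonated epoxide with inversion at C5, the tertiary carbon remote from the electron-poor dienal and the one that gives the trans-diaxial product from the half-chair with equatorial C3 hydroxyl (Fürst–Plattner rule), so that C5 becomes R while the C6–O bond and the 6R centre are untouched.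

**Union**

Step 18
Reactants: 16 diethyl [(2E,4E,6E,8E,10E,12E)-2,7,11-trimethyl-13-(tributylstannyl)trideca-2,4,6,8,10,12-hexaen-1-yl]phosphonate; 24 (2E,4E)-3-methyl-5-[(1R,2R,4S)-1,2,4-trihydroxy-2,6,6-trimethylcyclohexyl]penta-2,4-dienal
Product: 26 (1R,2R,4S)-2,6,6-trimethyl-1-[(1E,3E,5E,7E,9E,11E,13E,15E,17E)-3,7,12,16-tetramethyl-18-(tributylstannyl)octadeca-1,3,5,7,9,11,13,15,17-nonaen-1-yl]cyclohexane-1,2,4-triol, via sodium carbanion 25 (not isolated)
Conditions: 16 (2 equiv), NaN(SiMe3)2 (1.9 equiv), THF, −78 °C; then 24, −78 → 0 °C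
Reagents that add atoms: none
Why: Horner–Wadsworth–Emmons olefination: the delocalised carbanion of 16, far less basic than an alkoxide, should add through its α-carbon to the unprotected aldehyde and eliminate phosphate to form the C11=C12 bond with E geometry; no stereocentre is touched.

Step 19
Reactants: 26 (1R,2R,4S)-2,6,6-trimethyl-1-[(1E,3E,5E,7E,9E,11E,13E,15E,17E)-3,7,12,16-tetramethyl-18-(tributylstannyl)octadeca-1,3,5,7,9,11,13,15,17-nonaen-1-yl]cyclohexane-1,2,4-triol; 7 S-phenyl (4S)-2,2-dimethyl-6-oxo-4-(tetradecanoyloxy)heptanethioate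
Product: 27 the target, (3S,5R,6R,3'S)-3,5,6-trihydroxy-5',6'-dioxo-5,6-dihydro-5',6'-seco-β,β-caroten-3'-yl tetradecanoate
Conditions: Pd2(dba)3 (2.5 mol %), P(2-furyl)3 (10 mol %), CuO2PPh2 (1.5 equiv), THF, rt → 40 °C, dark
Reagents that add atoms: none
Why: Zerovalent palladium should insert into the C(acyl)–S bond of 7, activated by binding of the sulfur to monovalent copper; the alkenyl group of 26 then passes from tin to palladium, the phosphinate taking up tin, and reductive elimination forms the C6'–C7' bond of the enone. The closest known reaction type is the palladium-catalysed, copper diphenylphosphinate-mediated ketone synthesis from thiol esters and organostannanes (Liebeskind–Srogl family). No ring is closed and no stereocentre is created; the E geometry of C7'=C8' is carried over because tin–palladium exchange at an alkenyl carbon proceeds with retention. The step needs chemoselectivity for the thioester over the myristate, the methyl ketone, three free hydroxyls and nine conjugated double bonds, and this is secured by the neutral, base-free medium, in which the myristate β to the C5' ketone cannot be lost by E1cB elimination and the tertiary allylic C6 hydroxyl is not ionised. The acyl carbon C6' sits on the quaternary C1', so the acyl donor has no α-hydrogen, cannot form a ketene or enolise, and its acylpalladium should resist decarbonylation, which would have to give a tertiary alkylpalladium.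

**Compound list**

1 | (4R,6R)-4-hydroxy-2,2,6-trimethylcyclohexan-1-one (actinol) | O[C@@H]1C[C@@H](C)C(=O)C(C)(C)C1 | starting material
2 | tetradecanoyl chloride | CCCCCCCCCCCCCC(=O)Cl | starting material
3 | (1R,3R)-3,5,5-trimethyl-4-oxocyclohexyl tetradecanoate | CCCCCCCCCCCCCC(=O)O[C@@H]1C[C@@H](C)C(=O)C(C)(C)C1 | intermediate
4 | (1R)-3,5,5-trimethyl-4-(trimethylsilyloxy)cyclohex-3-en-1-yl tetradecanoate | CCCCCCCCCCCCCC(=O)O[C@@H]1CC(C)=C(O[Si](C)(C)C)C(C)(C)C1 | intermediate
5 | trimethylsilyl (4S)-2,2-dimethyl-6-oxo-4-(tetradecanoyloxy)heptanoate (not isolated) | CCCCCCCCCCCCCC(=O)O[C@H](CC(C)=O)CC(C)(C)C(=O)O[Si](C)(C)C | intermediate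
6 | (4S)-2,2-dimethyl-6-oxo-4-(tetradecanoyloxy)heptanoic acid | CCCCCCCCCCCCCC(=O)O[C@H](CC(C)=O)CC(C)(C)C(=O)O | intermediate
7 | S-phenyl (4S)-2,2-dimethyl-6-oxo-4-(tetradecanoyloxy)heptanethioate | CCCCCCCCCCCCCC(=O)O[C@H](CC(C)=O)CC(C)(C)C(=O)Sc1ccccc1 | intermediate
8 | (2E)-3-methylpent-2-en-4-yn-1-ol | C#C/C(C)=C/CO | starting material
9 | (2E,4E)-3-methyl-5-(tributylstannyl)penta-2,4-dien-1-ol | CCCC[Sn](CCCC)(CCCC)/C=C/C(C)=C/CO | intermediate
10 | (2E,4E)-3-methyl-5-(tributylstannyl)penta-2,4-dienal | CCCC[Sn](CCCC)(CCCC)/C=C/C(C)=C/C=O | intermediate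
11 | (2E,4E,6E)-2,7-dimethylocta-2,4,6-trienedial | O=C/C(C)=C/C=C/C=C(C)/C=O | starting material
12 | (2E,4E,6E)-2,7-dimethylocta-2,4,6-triene-1,8-diol | OC/C(C)=C/C=C/C=C(C)/CO | intermediate
13 | (2E,4E,6E)-1,8-dibromo-2,7-dimethylocta-2,4,6-triene | BrC/C(C)=C/C=C/C=C(C)/CBr | intermediate
14 | tetraethyl [(2E,4E,6E)-2,7-dimethylocta-2,4,6-triene-1,8-diyl]bis(phosphonate) | CCOP(=O)(OCC)C/C(C)=C/C=C/C=C(C)/CP(=O)(OCC)OCC | intermediate
15 | sodium salt of the monocarbanion of 14 (not isolated) | [Na+].CCOP(=O)(OCC)[CH-]/C(C)=C/C=C/C=C(C)/CP(=O)(OCC)OCC | intermediate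
16 | diethyl [(2E,4E,6E,8E,10E,12E)-2,7,11-trimethyl-13-(tributylstannyl)trideca-2,4,6,8,10,12-hexaen-1-yl]phosphonate | CCOP(=O)(OCC)C/C(C)=C/C=C/C=C(C)/C=C/C=C(C)/C=C/[Sn](CCCC)(CCCC)CCCC | intermediate
17 | (4R,6R)-4-(tert-butyldimethylsilyloxy)-2,2,6-trimethylcyclohexan-1-one | CC(C)(C)[Si](C)(C)O[C@@H]1C[C@@H](C)C(=O)C(C)(C)C1 | intermediate
18 | potassium (4R)-4-(tert-butyldimethylsilyloxy)-2,6,6-trimethylcyclohex-1-en-1-olate (not isolated) | [K+].CC(C)(C)[Si](C)(C)O[C@@H]1CC(C)=C([O-])C(C)(C)C1 | intermediate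
19 | (4R)-4-(tert-butyldimethylsilyloxy)-2,6,6-trimethylcyclohex-1-en-1-yl trifluoromethanesulfonate | CC(C)(C)[Si](C)(C)O[C@@H]1CC(C)=C(OS(=O)(=O)C(F)(F)F)C(C)(C)C1 | intermediate
20 | (2E,4E)-5-[(4R)-4-(tert-butyldimethylsilyloxy)-2,6,6-trimethylcyclohex-1-en-1-yl]-3-methylpenta-2,4-dien-1-ol | CC(C)(C)[Si](C)(C)O[C@@H]1CC(C)=C(/C=C/C(C)=C/CO)C(C)(C)C1 | intermediate
21 | (2E,4E)-5-[(4R)-4-(tert-butyldimethylsilyloxy)-2,6,6-trimethylcyclohex-1-en-1-yl]-3-methylpenta-2,4-dienal | CC(C)(C)[Si](C)(C)O[C@@H]1CC(C)=C(/C=C/C(C)=C/C=O)C(C)(C)C1 | intermediate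
22 | (2E,4E)-5-[(4R)-4-hydroxy-2,6,6-trimethylcyclohex-1-en-1-yl]-3-methylpenta-2,4-dienal | O[C@@H]1CC(C)=C(/C=C/C(C)=C/C=O)C(C)(C)C1 | intermediate
23 | (2E,4E)-5-[(1R,4S,6S)-4-hydroxy-2,2,6-trimethyl-7-oxabicyclo[4.1.0]heptan-1-yl]-3-methylpenta-2,4-dienal | O=C/C=C(C)/C=C/[C@@]1(O2)C(C)(C)C[C@H](O)C[C@@]12C | intermediate
24 | (2E,4E)-3-methyl-5-[(1R,2R,4S)-1,2,4-trihydroxy-2,6,6-trimethylcyclohexyl]penta-2,4-dienal | O=C/C=C(C)/C=C/[C@@]1(O)C(C)(C)C[C@H](O)C[C@@]1(C)O | intermediate
25 | sodium salt of the α-carbanion of 16 (not isolated) | [Na+].CCOP(=O)(OCC)[CH-]/C(C)=C/C=C/C=C(C)/C=C/C=C(C)/C=C/[Sn](CCCC)(CCCC)CCCC | intermediate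
26 | (1R,2R,4S)-2,6,6-trimethyl-1-[(1E,3E,5E,7E,9E,11E,13E,15E,17E)-3,7,12,16-tetramethyl-18-(tributylstannyl)octadeca-1,3,5,7,9,11,13,15,17-nonaen-1-yl]cyclohexane-1,2,4-triol | CCCC[Sn](CCCC)(CCCC)/C=C/C(C)=C/C=C/C(C)=C/C=C/C=C(C)/C=C/C=C(C)/C=C/[C@@]1(O)C(C)(C)C[C@H](O)C[C@@]1(C)O | intermediate
27 | (3S,5R,6R,3'S)-3,5,6-trihydroxy-5',6'-dioxo-5,6-dihydro-5',6'-seco-β,β-caroten-3'-yl tetradecanoate (CNP0338190.1) | CCCCCCCCCCCCCC(=O)O[C@H](CC(C)=O)CC(C)(C)C(=O)/C=C/C(C)=C/C=C/C(C)=C/C=C/C=C(C)/C=C/C=C(C)/C=C/[C@@]1(O)C(C)(C)C[C@H](O)C[C@@]1(C)O | target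

**Count and risks**

Total step count: 19. Longest linear sequence: 9 steps (1 → 17 → 19 → 20 → 21 → 22 → 23 → 24 → 26 → 27; steps 11 to 19).

Steps most likely to fail:

1. Step 19. Oxidative addition into the hindered α-quaternary thioester may be slower than copper-promoted homocoupling or protodestannylation of the nonaenylstannane, and the polyene may isomerise or degrade during a long reaction. The fallback replaces the acyl cross-coupling by carbonyl addition and oxidation; it sets out from 7 and 26 and returns at 27. Thioester 7 is reduced (Et3SiH, Pd/C, acetone; Fukuyama reduction) to the aldehyde (4S)-6,6-dimethyl-2,7-dioxoheptan-4-yl tetradecanoate F1. Stannane 26 is converted by tin–iodine exchange (I2, CH2Cl2, −78 °C) to (1R,2R,4S)-1-[(1E,3E,5E,7E,9E,11E,13E,15E,17E)-18-iodo-3,7,12,16-tetramethyloctadeca-1,3,5,7,9,11,13,15,17-nonaen-1-yl]-2,6,6-trimethylcyclohexane-1,2,4-triol F2. Nozaki–Hiyama–Kishi coupling of F2 with F1 (CrCl2, NiCl2 cat., DMSO/THF), which should choose the aldehyde over the methyl ketone, gives the 6'-hydroxy analogue of the target F3 as both C6' epimers. MnO2, which oxidises only the allylic carbinol, should then convert both epimers to 27.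

2. Step 17. Ring opening may start at the allylic C6 instead of C5, or run through a free C5 cation, which would lose the inversion at C5 or divert into ring contraction by a 1,2-shift.

3. Step 18. Proton transfer from the three free hydroxyls and aggregation of the resulting alkoxides may stall the olefination, and a slow reaction would erode the E selectivity at C11=C12 and expose the stannane to degradation. The fallback carries the triol as silyl ethers through the olefination; it sets out from 24 and 16 and returns at 26. Aldehyde 24 is persilylated (N-(trimethylsilyl)imidazole, CH2Cl2, rt → 40 °C) to (2E,4E)-3-methyl-5-[(1R,2R,4S)-2,6,6-trimethyl-1,2,4-tris(trimethylsilyloxy)cyclohexyl]penta-2,4-dienal F4. Olefination with carbanion 25 (from 16, as in step 18) gives the tris(trimethylsilyl) ether of 26 F5, and Bu4NF (THF, 0 °C) removes the three silyl groups to give 26.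

**Further compounds**

F1 | step 19 | (4S)-6,6-dimethyl-2,7-dioxoheptan-4-yl tetradecanoate | CCCCCCCCCCCCCC(=O)O[C@H](CC(C)=O)CC(C)(C)C=O
F2 | step 19 | (1R,2R,4S)-1-[(1E,3E,5E,7E,9E,11E,13E,15E,17E)-18-iodo-3,7,12,16-tetramethyloctadeca-1,3,5,7,9,11,13,15,17-nonaen-1-yl]-2,6,6-trimethylcyclohexane-1,2,4-triol | I/C=C/C(C)=C/C=C/C(C)=C/C=C/C=C(C)/C=C/C=C(C)/C=C/[C@@]1(O)C(C)(C)C[C@H](O)C[C@@]1(C)O
F3 | step 19 | 6'-hydroxy analogue of 27 (6'-carbinol in place of the 6'-ketone, both C6' epimers) | CCCCCCCCCCCCCC(=O)O[C@H](CC(C)=O)CC(C)(C)C(O)/C=C/C(C)=C/C=C/C(C)=C/C=C/C=C(C)/C=C/C=C(C)/C=C/[C@@]1(O)C(C)(C)C[C@H](O)C[C@@]1(C)O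
F4 | step 18 | (2E,4E)-3-methyl-5-[(1R,2R,4S)-2,6,6-trimethyl-1,2,4-tris(trimethylsilyloxy)cyclohexyl]penta-2,4-dienal | O=C/C=C(C)/C=C/[C@@]1(O[Si](C)(C)C)C(C)(C)C[C@H](O[Si](C)(C)C)C[C@@]1(C)O[Si](C)(C)C
F5 | step 18 | tris(trimethylsilyl) ether of 26 | CCCC[Sn](CCCC)(CCCC)/C=C/C(C)=C/C=C/C(C)=C/C=C/C=C(C)/C=C/C=C(C)/C=C/[C@@]1(O[Si](C)(C)C)C(C)(C)C[C@H](O[Si](C)(C)C)C[C@@]1(C)O[Si](C)(C)C
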